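(The readings stem from a simulated flask on assumed constants; the scatter is artificial.)

all flasks: reagent 0.725 M; impurity 37 mM

| charge | substrate | free catalyst | remark | time |
|---|---|---|---|---|
| red | 0.29 M | 19 mM | run made earlier |  |
| amber | 0.29 M | 44 mM | run made earlier |  |
| violet | 0.14 M | 29 mM | run made earlier |  |
| flask | 0.29 M | 29 mM |  | 2.0 min |

- red (time / min: open intermediate / %, target / %): 0.200: 58.7, 7.2; 0.333: 56.7, 6.7; 0.417: 58.8, 8.5; 0.667: 57.2, 8.9; 1.00: 57.8, 7.3; 1.50: 57.0, 9.6; 2.50: 57.3, 7.2
- amber (time / min: open intermediate / %, target / %): 0.167: 51.2, 46.4; 0.333: 42.0, 56.9; 0.667: 33.5, 65.7; 1.00: 30.5, 65.9; 1.33: 30.5, 65.8; 2.00: 29.9, 67.2; 2.50: 30.8, 68.1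
- violet (time / min: open intermediate / %, target / %): 0.200: 69.5, 20.5; 0.667: 69.0, 20.3; 1.00: 66.2, 21.9; 1.50: 66.7, 21.6; 2.50: 67.2, 20.3

(readings scatter by 1 percentage point)



- concentration of open intermediate at 2.0 min, in M
- concentration of target at 2.0 min, in M
- concentration of substrate at 2.0 min, in M
- concentration of reagent at 2.0 min, in M

1. The millimolar of catalyst was my unit: I let each one of free catalyst take one of impurity with it. In the flask 29 mM of catalyst met 37 mM of impurity, so I took catalyst as the limiting reagent of that loss, with 8.00 mM of impurity left over.

2. The red and violet runs stood flat within their scatter from their first readings at 0.200 min, well before 2.0 min, and the violet run had the flask's charges of catalyst and impurity, so I treated the loss in the flask as finished by the asked time. The logarithm of impurity charged over impurity left came to 1.53 for the flask; I called that logarithm the dose, the time integral of free catalyst in units of the poisoning's time constant.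

3. Bound from above on the substrate left in the flask: the red run, with less catalyst, read on average 34.4% of its substrate not found as open intermediate or target, which is 0.0999 M on this charge.

4. Bound from below on that substrate: the amber run, with more catalyst, read 0.00319 M on the same reckoning at its last reading, a difference of readings that carries their scatter.

5. Tightening: I assumed that substrate and impurity each fall at a rate of free catalyst times their own amount, so the percentage of substrate left follows the dose and not the substrate charge. The logarithm of substrate's fall per dose, a selectivity factor of substrate against impurity, read 1.48 in the red run. The violet run, with half the substrate and the flask's dose, read 11.4% unaccounted for, giving 1.42. So I carried the violet shares over, assuming further that the shares of target and open intermediate also stay with the substrate charge changed: substrate 0.0329 M, target 0.0607 M, open intermediate 0.196 M. Taking one reagent per target, an assumption no reading tests, left reagent at 0.664 M.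

6. The forecast, noting that “the stoichiometry of the later step is uncertain”, gave open intermediate 0.196 M, target 0.057 M, substrate 0.037 M, inside my bracket, and reagent 0.472 M, below mine.

7. The flask gave open intermediate 0.195 M, target 0.0603 M, substrate 0.0339 M and reagent 0.664 M.

    substrate + free catalyst → free catalyst + open intermediate (k = 35.0 M⁻¹ s⁻¹)
    free catalyst + target → spent catalyst B (k = 0.340 M⁻¹ s⁻¹)
    free catalyst + open intermediate ⇌ catalyst intermediate (K = 30.0 M⁻¹, k = 6.90 M⁻¹ s⁻¹)
    free catalyst + impurity → spent catalyst A (k = 24.0 M⁻¹ s⁻¹)
    reagent + catalyst intermediate → free catalyst + target (k = 19.0 M⁻¹ s⁻¹)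

The same reckoning went to a neighbour flask charged with 0.15 M of impurity, the other charges held. Its 29 mM of catalyst stood below that impurity, so its dose was 0.215. With the factor 1.48 this gave substrate left at 72.7% and impurity left at 80.7%. The neighbour at 2.00 min held impurity at 80.7% and substrate at 73.1%, which is 0.212 M.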